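The route rests on disconnecting C9–C10 and C6–C11 (atoms numbered in the order of the target SMILES), that is, the cis-fused junction that cyclohexane ring A (C6–C11) shares with δ-lactone ring B beside spiro carbon C16. One intramolecular Diels–Alder reaction of a C15 acrylate closes both rings and sets C9, C10 and C6. Its precursor is the 6-oxabicyclo[3.2.1]octane (ring C with the O21–C22 bridge) whose quaternary C16 carries the acryloyloxymethyl arm and an (E,E)-4-silyloxybutadienyl group. The C17 ketone is carried as its silyl enol ether, which makes the C15 unmasking chemoselective and enlarges the C17 flank. Ring A is then saturated and C6–O exchanged for the acrylic acid unit.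

Key step: step 9

Remark: in step 2 the ligand antipode is taken to be the one that leads to the C23 configuration of the target; otherwise its mirror image is used.

Step 1
Reactants: 1 4,4-dimethylcyclohex-2-en-1-one
Product: 2 4,4-dimethylcyclohexa-2,5-dien-1-one
Conditions: DDQ, 1,4-dioxane, reflux
Reagents that add atoms: none
Why: DDQ dehydrogenation of an enone (hydride abstraction from the dienol, then proton loss) can only introduce the C5–C6 double bond because C4 is quaternary, giving the achiral cross-conjugated dienone.

Step 2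
Reactants: 2 4,4-dimethylcyclohexa-2,5-dien-1-one; 3 (chloromethyl)(isopropoxy)dimethylsilane; 4 allyl bromide
Product: 7 (5R,6R)-6-allyl-5-{[isopropoxy(dimethyl)silyl]methyl}-4,4-dimethylcyclohex-2-en-1-one, via Grignard reagent 5 (not isolated), via magnesium dienolate 6 (not isolated)
Conditions: 3, Mg, Et2O, reflux; then 2, CuBr·SMe2 (5 mol %), (R)-1-[(S)-2-(diphenylphosphino)ferrocenyl]ethyldicyclohexylphosphine (6 mol %), t-BuOMe, −75 °C; then 4, DMPU, −75 to 0 °C
Reagents that add atoms: none
Why: Copper-catalysed enantioselective conjugate addition of a Grignard reagent under a chiral ferrocenyl diphosphine sets C23 by catalyst control of the enone face (the two enone units of 2 are equivalent and the second is masked in the cross-conjugated enolate), and the enolate is then C-allylated at C16 anti to the new substituent, which places the C9 chain regiospecifically.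

Step 3
Reactants: 7 (5R,6R)-6-allyl-5-{[isopropoxy(dimethyl)silyl]methyl}-4,4-dimethylcyclohex-2-en-1-one; 8 formaldehyde
Product: 11 [(1S,6S)-1-allyl-6-{[isopropoxy(dimethyl)silyl]methyl}-5,5-dimethyl-2-oxocyclohex-3-en-1-yl]methyl pivalate, via lithium dienolate 9 (not isolated), via lithium aldolate 10 (not isolated)
Conditions: LiN(i-Pr)2, THF, −78 to −40 °C; 8 (gas, from cracked paraformaldehyde), −78 °C; then t-BuCOCl, −78 to 0 °C
Reagents that add atoms: pivaloyl chloride CC(C)(C)C(=O)Cl
Why: C16 carries the only enolisable hydrogen of enone 7, and the aldol addition of its lithium dienolate to formaldehyde should occur anti to the neighbouring C23 substituent (1,2-induction), setting quaternary C16 with C15 trans and the allyl group cis to C22, while in-situ pivaloylation of the aldolate blocks retro-aldol cleavage.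

Step 4
Reactants: 11 [(1S,6S)-1-allyl-6-{[isopropoxy(dimethyl)silyl]methyl}-5,5-dimethyl-2-oxocyclohex-3-en-1-yl]methyl pivalate
Product: 13 [(1S,2S,5S)-2-allyl-8,8-dimethyl-3-oxo-6-oxabicyclo[3.2.1]octan-2-yl]methyl pivalate, via hydroxymethyl enone 12 (not isolated)
Conditions: KF, KHCO3, 30% H2O2, THF/MeOH, 25 °C; then DBU (0.2 equiv), CH2Cl2, 25 °C
Reagents that add atoms: hydrogen peroxide OO
Why: Tamao–Fleming oxidation replaces silicon on C22 by hydroxyl, and the 5-exo-trig oxa-Michael addition of this axial hydroxymethyl group to C20 of the enone closes the O21–C22 bridge, the C20 configuration being dictated by the bridge itself and quaternary C16 being unable to enolise or to undergo retro-aldol loss.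

Step 5
Reactants: 13 [(1S,2S,5S)-2-allyl-8,8-dimethyl-3-oxo-6-oxabicyclo[3.2.1]octan-2-yl]methyl pivalate; 14 crotonaldehyde
Product: 15 [(1S,2S,5S)-8,8-dimethyl-3-oxo-2-[(2E)-4-oxobut-2-en-1-yl]-6-oxabicyclo[3.2.1]octan-2-yl]methyl pivalate
Conditions: 14 (5 equiv), second-generation Hoveyda–Grubbs catalyst RuCl2(H2IMes)(=CH-C6H4-2-O-i-Pr) (5 mol %), CH2Cl2, 40 °C
Reagents that add atoms: none
Why: Olefin cross-metathesis of the terminal alkene with excess crotonaldehyde extends the C9 chain by C6 and gives the (E)-enal under thermodynamic control, and it is run before any acrylate is present so that ring-closing metathesis cannot compete.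

Step 6
Reactants: 15 [(1S,2S,5S)-8,8-dimethyl-3-oxo-2-[(2E)-4-oxobut-2-en-1-yl]-6-oxabicyclo[3.2.1]octan-2-yl]methyl pivalate
Product: 16 [(1S,2S,5S)-3-(tert-butyldimethylsilyloxy)-2-[(1E,3E)-4-(tert-butyldimethylsilyloxy)buta-1,3-dien-1-yl]-8,8-dimethyl-6-oxabicyclo[3.2.1]oct-3-en-2-yl]methyl pivalate
Conditions: t-BuMe2SiOTf (2.5 equiv), Et3N (4 equiv), CH2Cl2, −78 to 0 °C
Reagents that add atoms: tert-butyldimethylsilyl trifluoromethanesulfonate CC(C)(C)[Si](C)(C)OS(=O)(=O)C(F)(F)F
Why: Soft enolisation with silyl triflate and amine converts the s-trans enal by γ-deprotonation at C9 into the (1E,3E)-silyloxydiene and, in the same operation, the C17 ketone (enolisable only toward C19) into its silyl enol ether, so that the pivalate is left as the only hydride-sensitive group.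

Step 7
Reactants: 16 bis-silyl dienol ether pivalate
Product: 17 [(1S,2S,5S)-3-(tert-butyldimethylsilyloxy)-2-[(1E,3E)-4-(tert-butyldimethylsilyloxy)buta-1,3-dien-1-yl]-8,8-dimethyl-6-oxabicyclo[3.2.1]oct-3-en-2-yl]methanol
Conditions: i-Bu2AlH (2.5 equiv), CH2Cl2, −78 °C; aq. potassium sodium tartrate
Reagents that add atoms: none
Why: Reductive cleavage of the pivalate ester with i-Bu2AlH at low temperature frees the neopentyl C15 alcohol, the silyl enol ethers, the diene and the bridging ether being inert to the hydride.

Step 8
Reactants: 17 C15 alcohol; 18 acryloyl chloride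
Product: 19 C15 acrylate of 17 (cycloaddition precursor; C16 bears the (1E,3E)-4-silyloxybutadienyl group endo and the acryloyloxymethyl arm exo; C17 as silyl enol ether)
Conditions: 18, Et3N, DMAP (cat.), BHT, CH2Cl2, −20 to 0 °C
Reagents that add atoms: none
Why: O-Acylation of the primary alcohol with acryloyl chloride under amine and DMAP catalysis installs the dienophile, since silyl enol ethers do not react with acid chlorides in the absence of a Lewis acid.

Step 9
Reactants: 19 C15 acrylate (cycloaddition precursor)
Product: 21 C6-silyloxy cyclohexene spiro-lactone ketone (rings A and B cis-fused; C6–OSi cis to C16; C17 ketone), via bis-silyl cycloadduct 20 (not isolated)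
Conditions: BHT, toluene (0.005 M), 180 °C, sealed base-washed tube; then 1 M HCl, THF, 0 °C
Reagents that add atoms: none
Why: Thermal, concerted but asynchronous [4+2] cycloaddition (a type 1 intramolecular Diels–Alder reaction of an ester-tethered dienyl acrylate giving a fused δ-lactone) between the (E,E)-silyloxydiene C6–C9 and the acrylate C10=C11, with quaternary C16 supplying the gem-disubstituent effect that offsets the cost of the s-cis ester rotamer. Ring A closes as the new cyclohexene through both forming bonds (C9–C10 and C6–C11), and ring B closes in the fused mode as the six-membered lactone made of the tether C16–C15–O14–C12 and the C9–C10 bond, the four-atom tether excluding the bridged regiochemistry that the silyloxy group would otherwise favour. C10 is set by the endo (carbonyl under the diene) half-chair transition state, which gives the cis ring fusion; C6 follows from the E geometry of the silyloxy terminus (cis to C16, removed later); C9 is set by the diene face, which C16 controls. The selectivity needed is this π-facial one: C9 is the equatorial (endo) substituent of C16 and eclipses the C17–O18 bond, so the silyloxy-bearing C17 flank screens the sector between C15 and C17, and the acrylate, anchored to the axial C15, should reach the diene through the C15/C23 sector where only H23 projects, placing H9 next to C23 and C8 next to C17 as in the target. High dilution, a radical inhibitor and base-washed glass guard against polymerisation and protodesilylation, and the C17 enol ether is hydrolysed on acidic work-up without forming an enolate, while the allylic silyl ether at C6 survives.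

Step 10
Reactants: 21 C6-silyloxy cyclohexene spiro-lactone ketone
Product: 22 C6-silyloxy cyclohexane spiro-lactone ketone (C7–C8 saturated)
Conditions: H2 (1 atm), Pd/C, EtOAc, 25 °C
Reagents that add atoms: none
Why: Heterogeneous hydrogenation saturates the cis-disubstituted C7=C8 alkene (no new stereocentre) and leaves ketone, lactone and silyl ether untouched, so that the later C6 radical is not allylic.

Step 11
Reactants: 22 C6-silyloxy cyclohexane spiro-lactone ketone
Product: 23 C6 alcohol (hydroxyl cis to C16 and C12)
Conditions: HF·pyridine, pyridine, THF, 0 to 25 °C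
Reagents that add atoms: none
Why: Fluoride cleavage of the secondary silyl ether under mildly acidic, non-basic conditions spares the lactone, the β-alkoxy ketone and the epimerisable C10 and avoids alkoxide-driven acyl transfer to the C6 oxygen.

Step 12
Reactants: 23 C6 alcohol
Product: 24 C6 iodide (iodine trans to C16)
Conditions: I2, PPh3, imidazole, toluene, 25 to 60 °C
Reagents that add atoms: iodine II
Why: Appel iodination (displacement of the alkoxyphosphonium by iodide with inversion) converts the secondary alcohol into the iodide under near-neutral conditions, and its C6 configuration is immaterial because the next step passes through the C6 radical.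

Step 13
Reactants: 24 C6 iodide; 25 2-bromopropene
Product: 26 C6 isopropenyl spiro-lactone ketone (isopropenyl equatorial and trans to C16)
Conditions: 25 (3 equiv), NiBr2(dme) (10 mol %), 4,4′-di-tert-butyl-2,2′-bipyridine (12 mol %), Zn, DMA, 25 °C
Reagents that add atoms: none
Why: Nickel-catalysed reductive cross-electrophile coupling joins the secondary iodide to the alkenyl bromide through a C6 radical that is captured by the alkenylnickel species on the equatorial side, away from the axial C12 carbonyl on C10, which should set C6 with the isopropenyl group equatorial and trans to C16.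

Step 14
Reactants: 26 C6 isopropenyl spiro-lactone ketone
Product: 28 α-substituted acrolein (C3 aldehyde), via allylic alcohol 27 (not isolated)
Conditions: SeO2 (0.3 equiv), t-BuOOH, CH2Cl2, 25 °C; then Dess–Martin periodinane, CH2Cl2, 25 °C
Reagents that add atoms: selenium dioxide O=[Se]=O, tert-butyl hydroperoxide CC(C)(C)OO
Why: SeO2 allylic oxidation (ene reaction, then [2,3]-sigmatropic shift) functionalises the methyl group of the 1,1-disubstituted alkene in preference to the tertiary C6–H, and Dess–Martin oxidation of the resulting primary allylic alcohol gives the enal without touching any stereocentre.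

Step 15
Reactants: 28 α-substituted acrolein
Product: 29 target acid CNP0268721.1
Conditions: NaClO2, NaH2PO4, 2-methylbut-2-ene, t-BuOH/H2O, 0 to 25 °C
Reagents that add atoms: sodium chlorite [Na+].[O-]Cl=O
Why: Pinnick oxidation converts the α-substituted acrolein into the acrylic acid under buffered conditions with a hypochlorite scavenger, leaving the 1,1-disubstituted alkene, the ketone, the lactone and C10 unchanged.

Compound list
1 | 4,4-dimethylcyclohex-2-en-1-one | CC1(C)CCC(=O)C=C1 | starting material
2 | 4,4-dimethylcyclohexa-2,5-dien-1-one | CC1(C)C=CC(=O)C=C1 | intermediate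
3 | (chloromethyl)(isopropoxy)dimethylsilane | CC(C)O[Si](C)(C)CCl | starting material
4 | allyl bromide | C=CCBr | starting material
5 | [(isopropoxydimethylsilyl)methyl]magnesium chloride (Grignard reagent) | CC(C)O[Si](C)(C)C[Mg]Cl | intermediate
6 | chloromagnesium dienolate of the conjugate adduct (C23 as in the target) | CC(C)O[Si](C)(C)C[C@@H]1C=C(O[Mg]Cl)C=CC1(C)C | intermediate
7 | (5R,6R)-6-allyl-5-{[isopropoxy(dimethyl)silyl]methyl}-4,4-dimethylcyclohex-2-en-1-one | C=CC[C@H]1C(=O)C=CC(C)(C)[C@@H]1C[Si](C)(C)OC(C)C | intermediate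
8 | formaldehyde (monomer from paraformaldehyde) | C=O | starting material
9 | lithium dienolate of 7 | [Li]OC1=C(CC=C)[C@@H](C[Si](C)(C)OC(C)C)C(C)(C)C=C1 | intermediate
10 | lithium aldolate (C16 hydroxymethylated, C15 trans to C22) | C=CC[C@]1(CO[Li])C(=O)C=CC(C)(C)[C@@H]1C[Si](C)(C)OC(C)C | intermediate
11 | [(1S,6S)-1-allyl-6-{[isopropoxy(dimethyl)silyl]methyl}-5,5-dimethyl-2-oxocyclohex-3-en-1-yl]methyl pivalate | C=CC[C@]1(COC(=O)C(C)(C)C)C(=O)C=CC(C)(C)[C@@H]1C[Si](C)(C)OC(C)C | intermediate
12 | [(1S,6S)-1-allyl-6-(hydroxymethyl)-5,5-dimethyl-2-oxocyclohex-3-en-1-yl]methyl pivalate | C=CC[C@]1(COC(=O)C(C)(C)C)C(=O)C=CC(C)(C)[C@@H]1CO | intermediate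
13 | [(1S,2S,5S)-2-allyl-8,8-dimethyl-3-oxo-6-oxabicyclo[3.2.1]octan-2-yl]methyl pivalate | CC(C)(C)C(=O)OC[C@@]1(CC=C)C(=O)C[C@@H]2OC[C@H]1C2(C)C | intermediate
14 | (E)-crotonaldehyde | C/C=C/C=O | starting material
15 | [(1S,2S,5S)-8,8-dimethyl-3-oxo-2-[(2E)-4-oxobut-2-en-1-yl]-6-oxabicyclo[3.2.1]octan-2-yl]methyl pivalate | CC(C)(C)C(=O)OC[C@@]1(C/C=C/C=O)C(=O)C[C@@H]2OC[C@H]1C2(C)C | intermediate
16 | [(1S,2S,5S)-3-(tert-butyldimethylsilyloxy)-2-[(1E,3E)-4-(tert-butyldimethylsilyloxy)buta-1,3-dien-1-yl]-8,8-dimethyl-6-oxabicyclo[3.2.1]oct-3-en-2-yl]methyl pivalate | CC(C)(C)C(=O)OC[C@@]1(/C=C/C=C/O[Si](C)(C)C(C)(C)C)C(O[Si](C)(C)C(C)(C)C)=C[C@@H]2OC[C@H]1C2(C)C | intermediate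
17 | [(1S,2S,5S)-3-(tert-butyldimethylsilyloxy)-2-[(1E,3E)-4-(tert-butyldimethylsilyloxy)buta-1,3-dien-1-yl]-8,8-dimethyl-6-oxabicyclo[3.2.1]oct-3-en-2-yl]methanol | OC[C@@]1(/C=C/C=C/O[Si](C)(C)C(C)(C)C)C(O[Si](C)(C)C(C)(C)C)=C[C@@H]2OC[C@H]1C2(C)C | intermediate
18 | acryloyl chloride | C=CC(=O)Cl | starting material
19 | C15 acrylate of 17 (cycloaddition precursor, C17 masked as silyl enol ether) | C=CC(=O)OC[C@@]1(/C=C/C=C/O[Si](C)(C)C(C)(C)C)C(O[Si](C)(C)C(C)(C)C)=C[C@@H]2OC[C@H]1C2(C)C | intermediate
20 | bis-silyl cycloadduct (rings A and B cis-fused, C6–OSi cis to C16, C17 silyl enol ether) | CC(C)(C)[Si](C)(C)O[C@H]1C=C[C@@H]2[C@H](C1)C(=O)OC[C@]21C(O[Si](C)(C)C(C)(C)C)=C[C@@H]2OC[C@H]1C2(C)C | intermediate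
21 | C6-silyloxy cyclohexene spiro-lactone ketone, (6R,9R,10S,16S,20S,23S) in SMILES numbering | CC(C)(C)[Si](C)(C)O[C@H]1C=C[C@@H]2[C@H](C1)C(=O)OC[C@]21C(=O)C[C@@H]2OC[C@H]1C2(C)C | intermediate
22 | C6-silyloxy cyclohexane spiro-lactone ketone | CC(C)(C)[Si](C)(C)O[C@H]1CC[C@@H]2[C@H](C1)C(=O)OC[C@]21C(=O)C[C@@H]2OC[C@H]1C2(C)C | intermediate
23 | C6 alcohol (hydroxyl cis to C16) | O[C@H]1CC[C@@H]2[C@H](C1)C(=O)OC[C@]21C(=O)C[C@@H]2OC[C@H]1C2(C)C | intermediate
24 | C6 iodide (iodine trans to C16) | I[C@@H]1CC[C@@H]2[C@H](C1)C(=O)OC[C@]21C(=O)C[C@@H]2OC[C@H]1C2(C)C | intermediate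
25 | 2-bromopropene | C=C(C)Br | starting material
26 | C6 isopropenyl spiro-lactone ketone (isopropenyl trans to C16) | C=C(C)[C@@H]1CC[C@@H]2[C@H](C1)C(=O)OC[C@]21C(=O)C[C@@H]2OC[C@H]1C2(C)C | intermediate
27 | allylic alcohol (C3 hydroxymethyl) | C=C(CO)[C@@H]1CC[C@@H]2[C@H](C1)C(=O)OC[C@]21C(=O)C[C@@H]2OC[C@H]1C2(C)C | intermediate
28 | α-substituted acrolein (C3 aldehyde) | C=C(C=O)[C@@H]1CC[C@@H]2[C@H](C1)C(=O)OC[C@]21C(=O)C[C@@H]2OC[C@H]1C2(C)C | intermediate
29 | CNP0268721.1, (6R,9R,10S,16S,20S,23S) in SMILES numbering | C=C(C(=O)O)[C@@H]1CC[C@@H]2[C@H](C1)C(=O)OC[C@]21C(=O)C[C@@H]2OC[C@H]1C2(C)C | target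

Total step count: 15. Longest linear sequence: 15 steps (1 to 29).

Steps most likely to fail

Step 9. The acrylate may add to the other face of the diene and give the C9 epimer, or the silyl dienol ether may be lost by protodesilylation before the s-cis ester rotamer reacts. The fallback sets out from enal 15 and comes back at 21; it changes the C17 flank from silyl enol ether to ketone, which alters both the screening next to the diene and the thermal behaviour. One equivalent of tert-butyldimethylsilyl triflate with triethylamine at −78 °C should silylate only the enal and give keto dienol ether pivalate F1. LiAlH4 then reduces pivalate and ketone to diol F2. Acryloyl chloride with 2,4,6-collidine at −40 °C acylates the primary C15 hydroxyl to give hydroxy acrylate F3. Parikh–Doering oxidation (SO3·pyridine, DMSO, Et3N) restores the ketone in keto acrylate F4. Thermolysis of F4 under the conditions of step 9 should then give 21 directly.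

Step 2. Enantioface discrimination may be insufficient, or 1,2-addition may compete, with the bulky α-silyl Grignard reagent. The fallback sets out from 1 and comes back at 7; C23 is set by hydride delivery instead of carbon delivery. Copper-catalysed addition of Grignard reagent 5 to 1 (CuI cat., Me3SiCl) gives racemic silyl enol ether F5. Saegusa–Ito oxidation (Pd(OAc)2, MeCN) gives the achiral β-substituted enone F6. Asymmetric copper hydride conjugate reduction (Cu(OAc)2, (S)-DTBM-SEGPHOS, polymethylhydrosiloxane), then MeLi and allyl bromide, gives trans allyl ketone F7. Kinetic enolisation on the CH2 side (LiN(i-Pr)2, Me3SiCl, −78 °C) gives silyl enol ether F8, and a second Saegusa–Ito oxidation gives 7.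

Step 13. The C6 radical may be captured on the axial face, or the iodide may be reduced or eliminated faster than it couples. The fallback sets out from 24 and comes back at 26. Zinc insertion (Zn, LiCl, THF) gives cyclohexylzinc iodide F9, whose C–Zn bond is configurationally labile and should settle in the equatorial position. Negishi coupling with 25 (Pd(OAc)2, 2-dicyclohexylphosphino-2′,6′-bis(dimethylamino)biphenyl, THF) then transfers the isopropenyl group with retention.

Further compounds
F1 | step 9 | keto dienol ether pivalate (C17 ketone, mono-silyl) | CC(C)(C)C(=O)OC[C@@]1(/C=C/C=C/O[Si](C)(C)C(C)(C)C)C(=O)C[C@@H]2OC[C@H]1C2(C)C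
F2 | step 9 | diol (C15 and C17 hydroxyls, either C17 epimer) | OC[C@@]1(/C=C/C=C/O[Si](C)(C)C(C)(C)C)C(O)C[C@@H]2OC[C@H]1C2(C)C
F3 | step 9 | hydroxy acrylate (C15 acrylate, C17 hydroxyl) | C=CC(=O)OC[C@@]1(/C=C/C=C/O[Si](C)(C)C(C)(C)C)C(O)C[C@@H]2OC[C@H]1C2(C)C
F4 | step 9 | keto acrylate (C15 acrylate, C17 ketone) | C=CC(=O)OC[C@@]1(/C=C/C=C/O[Si](C)(C)C(C)(C)C)C(=O)C[C@@H]2OC[C@H]1C2(C)C
F5 | step 2 | racemic trimethylsilyl enol ether of the conjugate adduct | CC(C)O[Si](C)(C)CC1C=C(O[Si](C)(C)C)CCC1(C)C
F6 | step 2 | 3-{[isopropoxy(dimethyl)silyl]methyl}-4,4-dimethylcyclohex-2-en-1-one | CC(C)O[Si](C)(C)CC1=CC(=O)CCC1(C)C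
F7 | step 2 | trans-2-allyl-3-{[isopropoxy(dimethyl)silyl]methyl}-4,4-dimethylcyclohexan-1-one (C23 as in the target) | C=CC[C@H]1C(=O)CCC(C)(C)[C@@H]1C[Si](C)(C)OC(C)C
F8 | step 2 | kinetic trimethylsilyl enol ether of F7 | C=CC[C@H]1C(O[Si](C)(C)C)=CCC(C)(C)[C@@H]1C[Si](C)(C)OC(C)C
F9 | step 13 | C6 cyclohexylzinc iodide (C6 configuration labile) | I[Zn]C1CC[C@@H]2[C@H](C1)C(=O)OC[C@]21C(=O)C[C@@H]2OC[C@H]1C2(C)C
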